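**Plan**
The retrosynthesis first cuts the C5 O–CH2OMe bond, then in one operation the O1–C8a and C4–C4a bonds of ring C, and last the C6–geranyl, C4a–Si and C8a–O–S bonds of a ring-A aryne precursor.
The enabling feature is that ring C is fused to ring A through the adjacent carbons C8a (bonded to O1) and C4a (bonded to the C4 carbonyl), with the C5 oxygen beside C4a. This is the pattern expected when an oxygen nucleophile and an acyl electrophile add across a 3-alkoxy-polarised aryne.
Forward, ring A is completed first from 5-methoxyresorcinol: differentiation of the two phenols, geranylation at C6, silylation at C4a and triflation at C8a-O.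
Ring C then closes in the aryne step with ring B already attached to the three-carbon partner, and the C5 MOM ether is removed last.
The single stereocenter C2 comes from asymmetric hydrogenation of an aryl β-keto ester to the (S)-carbinol. Its C–O bond is not broken afterwards, so (S) in the carbinol becomes (2S) in the flavanone, and the E alkene comes from geranyl bromide.

Key step: step 11

Assumptions on the chemistry: the (R)-BINAP ruthenium catalyst is taken to reduce the 3,4-dimethoxybenzoyl keto ester with the same facial sense as other aroylacetates, giving the (S)-carbinol. Ring-A carbons keep their flavanone numbers (C4a, C5 to C8, C8a) in all precursors. Geranyl stands for (2E)-3,7-dimethylocta-2,6-dien-1-yl.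

**Route**

Step 1
Reactants: 1 5-methoxyresorcinol
Product: 2 3-methoxy-5-(triisopropylsilyloxy)phenol
Conditions: TIPSCl (1.0 equiv), imidazole, DMF, 0 °C to rt
Reagents that add atoms: triisopropylsilyl chloride, CC(C)[Si](Cl)(C(C)C)C(C)C
Why: Statistical monosilylation of a symmetrical resorcinol with one equivalent of a bulky silyl chloride, with the bis-silyl ether and unreacted 1 separable and recyclable.

Step 2
Reactants: 2 3-methoxy-5-(triisopropylsilyloxy)phenol
Product: 3 triisopropyl[3-methoxy-5-(methoxymethoxy)phenoxy]silane
Conditions: MOMCl, iPr2NEt, CH2Cl2, 0 °C to rt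
Reagents that add atoms: chloromethyl methyl ether, COCCl
Why: O-alkylation of the remaining phenol with an α-chloro ether under amine base (MOM protection), to which the TIPS ether is inert.

Step 3
Reactants: 3 triisopropyl[3-methoxy-5-(methoxymethoxy)phenoxy]silane; 4 geranyl bromide
Product: 6 [4-geranyl-3-methoxy-5-(methoxymethoxy)phenoxy]triisopropylsilane, via C6 aryllithium 5 (not isolated)
Conditions: n-BuLi, THF, 0 °C to rt; then CuBr·SMe2 (10 mol %), 4, −78 °C to rt
Reagents that add atoms: none
Why: Directed ortho-metalation at the carbon flanked by OMOM and OMe (the bulky TIPS ether neither directs nor is attacked), followed by copper-catalysed SN2 allylation of the aryllithium at the primary carbon of geranyl bromide, which keeps the E alkene.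

Step 4
Reactants: 6 [4-geranyl-3-methoxy-5-(methoxymethoxy)phenoxy]triisopropylsilane
Product: 7 4-geranyl-3-methoxy-5-(methoxymethoxy)phenol
Conditions: TBAF, AcOH (1:1), THF, 0 °C
Reagents that add atoms: none
Why: Fluoride-mediated cleavage of the aryl silyl ether, buffered with acetic acid, leaves the MOM ether, the methyl ether and both alkenes untouched.

Step 5
Reactants: 7 4-geranyl-3-methoxy-5-(methoxymethoxy)phenol
Product: 8 4-geranyl-3-methoxy-5-(methoxymethoxy)phenyl N,N-diethylcarbamate
Conditions: NaH, THF, 0 °C; ClC(O)NEt2, 0 °C to rt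
Reagents that add atoms: N,N-diethylcarbamoyl chloride, CCN(CC)C(Cl)=O
Why: O-carbamoylation of the sodium phenoxide installs the strongest oxygen-based directing group for the next metalation.

Step 6
Reactants: 8 4-geranyl-3-methoxy-5-(methoxymethoxy)phenyl N,N-diethylcarbamate
Product: 10 4-geranyl-5-methoxy-3-(methoxymethoxy)-2-(trimethylsilyl)phenyl N,N-diethylcarbamate, via C4a aryllithium 9 (not isolated)
Conditions: s-BuLi, TMEDA, THF, −78 °C; TMSCl, −78 °C to rt
Reagents that add atoms: chlorotrimethylsilane, C[Si](C)(C)Cl
Why: Directed ortho-metalation of the O-aryl carbamate should occur at C4a, which lies between the carbamate and the chelating MOM ether, in preference to C8, which lies beside the weaker OMe director whose methyl group is pushed toward C8 by the C6 geranyl chain; holding the anion at −78 °C until silylation avoids the anionic ortho-Fries shift.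

Step 7
Reactants: 10 4-geranyl-5-methoxy-3-(methoxymethoxy)-2-(trimethylsilyl)phenyl N,N-diethylcarbamate
Product: 11 4-geranyl-5-methoxy-3-(methoxymethoxy)-2-(trimethylsilyl)phenol
Conditions: LiAlH4, THF, 0 °C to 40 °C; Rochelle-salt work-up
Reagents that add atoms: none
Why: Hydride reduction of the carbamate carbonyl releases the phenoxide, while the aryl silane, MOM ether and alkenes are inert to hydride and the non-acidic work-up avoids protodesilylation of the electron-rich ring.

Step 8
Reactants: 11 4-geranyl-5-methoxy-3-(methoxymethoxy)-2-(trimethylsilyl)phenol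
Product: 12 4-geranyl-5-methoxy-3-(methoxymethoxy)-2-(trimethylsilyl)phenyl trifluoromethanesulfonate
Conditions: Tf2O, pyridine, CH2Cl2, 0 °C
Reagents that add atoms: trifluoromethanesulfonic anhydride, O=S(=O)(OS(=O)(=O)C(F)(F)F)C(F)(F)F
Why: O-sulfonylation of the hindered phenol under pyridine buffering gives the 2-silylaryl triflate, the standard fluoride-triggered aryne precursor.

Step 9
Reactants: 13 ethyl 3-(3,4-dimethoxyphenyl)-3-oxopropanoate
Product: 14 ethyl (3S)-3-(3,4-dimethoxyphenyl)-3-hydroxypropanoate
Conditions: H2 (50 atm), RuCl2[(R)-BINAP] (1 mol %), EtOH, 50 °C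
Reagents that add atoms: none
Why: Noyori asymmetric hydrogenation of a β-keto ester, in which chelation of the keto ester to the BINAP ruthenium hydride fixes the face of hydride delivery, so that the (R)-ligand should set the (S)-carbinol (S because the aryl group outranks CH2CO2Et).

Step 10
Reactants: 14 ethyl (3S)-3-(3,4-dimethoxyphenyl)-3-hydroxypropanoate
Product: 15 ethyl (3S)-3-(3,4-dimethoxyphenyl)-3-(trimethylsilyloxy)propanoate
Conditions: TMSCl, imidazole, CH2Cl2, 0 °C; neutral work-up
Reagents that add atoms: chlorotrimethylsilane, C[Si](C)(C)Cl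
Why: O-silylation of the secondary alcohol turns it into a proton-free latent alkoxide without touching any bond to the stereocenter.

Step 11
Reactants: 12 4-geranyl-5-methoxy-3-(methoxymethoxy)-2-(trimethylsilyl)phenyl trifluoromethanesulfonate; 15 ethyl (3S)-3-(3,4-dimethoxyphenyl)-3-(trimethylsilyloxy)propanoate
Product: 18 (2S)-6-geranyl-7,3',4'-trimethoxy-5-(methoxymethoxy)flavanone, via ring-A aryne 16 (not isolated), via ammonium alkoxide 17 (not isolated)
Conditions: 15 (1.5 equiv), Bu4N[Ph3SiF2] (TBAT, 1.2 equiv, added slowly), THF, 0 °C to rt; pH 7 buffer quench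
Reagents that add atoms: none
Why: Proposed new method: fluoride from TBAT strips the aryl silicon of 12 with loss of triflate to give aryne 16 and also frees the proton-free alkoxide 17 from 15; the alkoxide oxygen adds to C8a and the resulting C4a aryl anion attacks the ester carbonyl, expelling ethoxide, which is silylated by remaining 15 so that the medium should not turn strongly basic. The closest known reaction type is the fluoride-triggered annulation of arynes with salicylate esters to xanthones, extended here from a phenoxide to a secondary alkoxide released from its silyl ether. Ring C closes by a 6-exo-trig acyl substitution (C4a onto C4) after the intermolecular O1–C8a bond formation. No stereocenter is formed: the C2–O bond of 15 is never broken, so its S configuration is carried into 18. The step needs regioselective addition to the unsymmetrical aryne, which the inductively withdrawing C5 methoxymethoxy group beside C4a should secure by directing the nucleophile to the distal carbon C8a and stabilising the charge at C4a. It also needs acylation to outrun protonation of the aryl anion, for which the silyl ether (no O–H), THF and fluoride in only slight excess are chosen.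

Step 12
Reactants: 18 (2S)-6-geranyl-7,3',4'-trimethoxy-5-(methoxymethoxy)flavanone
Product: 19 (2S)-6-geranyl-5-hydroxy-7,3',4'-trimethoxyflavanone
Conditions: HCl (ca. 1 M) in MeOH/THF, rt
Reagents that add atoms: none
Why: Acid-catalysed acetal exchange of the MOM ether with methanol, made unusually easy by the peri C4 carbonyl that hydrogen-bonds the freed C5 phenol, so dilute acid at room temperature should spare the geranyl alkenes and the C2 stereocenter.

**Compound list**
1 | 5-methoxyresorcinol (5-methoxybenzene-1,3-diol) | COc1cc(O)cc(O)c1 | starting material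
2 | 3-methoxy-5-(triisopropylsilyloxy)phenol | COc1cc(O)cc(O[Si](C(C)C)(C(C)C)C(C)C)c1 | intermediate
3 | triisopropyl[3-methoxy-5-(methoxymethoxy)phenoxy]silane | COCOc1cc(OC)cc(O[Si](C(C)C)(C(C)C)C(C)C)c1 | intermediate
4 | geranyl bromide, (2E)-1-bromo-3,7-dimethylocta-2,6-diene | BrC/C=C(\C)CCC=C(C)C | starting material
5 | [2-methoxy-6-(methoxymethoxy)-4-(triisopropylsilyloxy)phenyl]lithium, not isolated | [Li]c1c(OC)cc(O[Si](C(C)C)(C(C)C)C(C)C)cc1OCOC | intermediate
6 | [4-geranyl-3-methoxy-5-(methoxymethoxy)phenoxy]triisopropylsilane | COCOc1cc(O[Si](C(C)C)(C(C)C)C(C)C)cc(OC)c1C/C=C(\C)CCC=C(C)C | intermediate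
7 | 4-geranyl-3-methoxy-5-(methoxymethoxy)phenol | COCOc1cc(O)cc(OC)c1C/C=C(\C)CCC=C(C)C | intermediate
8 | 4-geranyl-3-methoxy-5-(methoxymethoxy)phenyl N,N-diethylcarbamate | CCN(CC)C(=O)Oc1cc(OC)c(C/C=C(\C)CCC=C(C)C)c(OCOC)c1 | intermediate
9 | [6-(diethylcarbamoyloxy)-3-geranyl-4-methoxy-2-(methoxymethoxy)phenyl]lithium, not isolated | CCN(CC)C(=O)Oc1cc(OC)c(C/C=C(\C)CCC=C(C)C)c(OCOC)c1[Li] | intermediate
10 | 4-geranyl-5-methoxy-3-(methoxymethoxy)-2-(trimethylsilyl)phenyl N,N-diethylcarbamate | CCN(CC)C(=O)Oc1cc(OC)c(C/C=C(\C)CCC=C(C)C)c(OCOC)c1[Si](C)(C)C | intermediate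
11 | 4-geranyl-5-methoxy-3-(methoxymethoxy)-2-(trimethylsilyl)phenol | COCOc1c(C/C=C(\C)CCC=C(C)C)c(OC)cc(O)c1[Si](C)(C)C | intermediate
12 | 4-geranyl-5-methoxy-3-(methoxymethoxy)-2-(trimethylsilyl)phenyl trifluoromethanesulfonate | COCOc1c(C/C=C(\C)CCC=C(C)C)c(OC)cc(OS(=O)(=O)C(F)(F)F)c1[Si](C)(C)C | intermediate
13 | ethyl 3-(3,4-dimethoxyphenyl)-3-oxopropanoate | CCOC(=O)CC(=O)c1ccc(OC)c(OC)c1 | starting material
14 | ethyl (3S)-3-(3,4-dimethoxyphenyl)-3-hydroxypropanoate | CCOC(=O)C[C@H](O)c1ccc(OC)c(OC)c1 | intermediate
15 | ethyl (3S)-3-(3,4-dimethoxyphenyl)-3-(trimethylsilyloxy)propanoate | CCOC(=O)C[C@H](O[Si](C)(C)C)c1ccc(OC)c(OC)c1 | intermediate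
16 | 4-geranyl-5-methoxy-3-(methoxymethoxy)benzyne (triple bond between C4a and C8a), not isolated | COCOC1=C(C/C=C(\C)CCC=C(C)C)C(OC)=CC#C1 | intermediate
17 | tetrabutylammonium (1S)-1-(3,4-dimethoxyphenyl)-3-ethoxy-3-oxopropan-1-olate, not isolated | CCOC(=O)C[C@H]([O-])c1ccc(OC)c(OC)c1.CCCC[N+](CCCC)(CCCC)CCCC | intermediate
18 | (2S)-6-geranyl-7,3',4'-trimethoxy-5-(methoxymethoxy)flavanone | COc1ccc([C@@H]2CC(=O)c3c(cc(OC)c(C/C=C(\C)CCC=C(C)C)c3OCOC)O2)cc1OC | intermediate
19 | (2S)-6-geranyl-5-hydroxy-7,3',4'-trimethoxyflavanone | COc1ccc([C@@H]2CC(=O)c3c(cc(OC)c(C/C=C(\C)CCC=C(C)C)c3O)O2)cc1OC | target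

**Count**
Total steps: 12. Longest linear sequence: 10 steps (steps 1 to 8, 11 and 12, from 1); the second branch (steps 9 and 10) joins at step 11.

**Steps most likely to fail**

Step 11. Three processes could defeat the annulation. The C4a aryl anion may be protonated before it reaches the ester, leaving an open aryl ether. The free alkoxide may fragment by retro-aldol cleavage or lose the elements of water by β-elimination. Base still present after ring closure may open ring C by retro-oxa-Michael reaction and erase the C2 configuration.
The fallback sets out from 8 and comes back at 18, using only known reaction types. Carbamate 8 is lithiated at C4a as in step 6 and the aryllithium is acylated with (2E)-3-(3,4-dimethoxyphenyl)-N-methoxy-N-methylprop-2-enamide. This should give the chalcone carbamate 2-[(2E)-3-(3,4-dimethoxyphenyl)prop-2-enoyl]-4-geranyl-5-methoxy-3-(methoxymethoxy)phenyl N,N-diethylcarbamate F1. Hydrolysis of the carbamate (KOH, EtOH, heat) should give the 2'-hydroxychalcone (2E)-3-(3,4-dimethoxyphenyl)-1-[3-geranyl-6-hydroxy-4-methoxy-2-(methoxymethoxy)phenyl]prop-2-en-1-one F2. An enantioselective intramolecular oxa-Michael addition under a cinchona-derived bifunctional thiourea catalyst then closes O1–C2 to 18. The catalyst series (quinine- or quinidine-based) that delivers the S configuration would have to be selected, and the enantiomeric purity may need to be raised by crystallisation. In this fallback the stereocenter is set by the catalyst after ring A is acylated, not carried in from 14.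

Step 6. Metalation may occur at C8 instead of C4a, the carbamoyl group may migrate to carbon on warming (anionic ortho-Fries shift), or the base may remove a benzylic-allylic proton of the geranyl CH2.
The fallback sets out from 7 and comes back at 18. Phenol 7 is silylated (TBSCl, imidazole) to tert-butyl[4-geranyl-3-methoxy-5-(methoxymethoxy)phenoxy]dimethylsilane F3. Treatment with s-BuLi and TMEDA should lithiate C4a, the only free position ortho to the MOM ether, and the ortho-lithiated silyl ether should undergo the 1,3 oxygen-to-carbon silyl shift (retro-Brook rearrangement) to 2-(tert-butyldimethylsilyl)-4-geranyl-5-methoxy-3-(methoxymethoxy)phenol F4. Triflation (Tf2O, pyridine) gives 2-(tert-butyldimethylsilyl)-4-geranyl-5-methoxy-3-(methoxymethoxy)phenyl trifluoromethanesulfonate F5. F5 takes the place of 12 in step 11, where the bulkier silyl group is expected to need a longer reaction time, and the route is rejoined at 18. There is no carbamate in this sequence, so no Fries shift is possible, and the regiochemistry rests on the MOM ether alone.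

Step 12. Acid may promote cyclisation of the geranyl chain onto the freed C5 phenol, or addition of methanol or HCl across the alkenes, before the acetal is fully cleaved.
The fallback sets out from 18 and comes back at 19. Treatment of 18 with TMSOTf and 2,2'-bipyridyl in CH2Cl2 at 0 °C should exchange the aryl MOM ether for a silyl ether without a protic acid, giving (2S)-6-geranyl-7,3',4'-trimethoxy-5-(trimethylsilyloxy)flavanone F6. Brief hydrolysis with water at neutral pH then releases 19.

**Further compounds**
F1 | step 11 | 2-[(2E)-3-(3,4-dimethoxyphenyl)prop-2-enoyl]-4-geranyl-5-methoxy-3-(methoxymethoxy)phenyl N,N-diethylcarbamate | CCN(CC)C(=O)Oc1cc(OC)c(C/C=C(\C)CCC=C(C)C)c(OCOC)c1C(=O)/C=C/c1ccc(OC)c(OC)c1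
F2 | step 11 | (2E)-3-(3,4-dimethoxyphenyl)-1-[3-geranyl-6-hydroxy-4-methoxy-2-(methoxymethoxy)phenyl]prop-2-en-1-one | COCOc1c(C/C=C(\C)CCC=C(C)C)c(OC)cc(O)c1C(=O)/C=C/c1ccc(OC)c(OC)c1
F3 | step 6 | tert-butyl[4-geranyl-3-methoxy-5-(methoxymethoxy)phenoxy]dimethylsilane | COCOc1cc(O[Si](C)(C)C(C)(C)C)cc(OC)c1C/C=C(\C)CCC=C(C)C
F4 | step 6 | 2-(tert-butyldimethylsilyl)-4-geranyl-5-methoxy-3-(methoxymethoxy)phenol | COCOc1c(C/C=C(\C)CCC=C(C)C)c(OC)cc(O)c1[Si](C)(C)C(C)(C)C
F5 | step 6 | 2-(tert-butyldimethylsilyl)-4-geranyl-5-methoxy-3-(methoxymethoxy)phenyl trifluoromethanesulfonate | COCOc1c(C/C=C(\C)CCC=C(C)C)c(OC)cc(OS(=O)(=O)C(F)(F)F)c1[Si](C)(C)C(C)(C)C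
F6 | step 12 | (2S)-6-geranyl-7,3',4'-trimethoxy-5-(trimethylsilyloxy)flavanone | COc1ccc([C@@H]2CC(=O)c3c(cc(OC)c(C/C=C(\C)CCC=C(C)C)c3O[Si](C)(C)C)O2)cc1OC
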